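**Retrosynthetic overview**

- Feature: in both four-carbon acyl units (the angelate and the central 2-(acyloxymethyl)but-2-enoate) the C4 methyl on C3 lies cis to that unit's own C1 carbonyl. This is the vinylic position a carbonyl-bound metal reaches through a five-membered ring of O, C1, C2, C3 and metal.
- Last disconnection: the cinnamyl ester C–O bond, giving the free diacyl acid and (E)-3,4-dimethoxycinnamyl alcohol, joined by Mitsunobu alkylation of the carboxylate.
- Key disconnection: both C3–C4 methyl bonds of the diacyl acid, giving 2-(methacryloyloxymethyl)acrylic acid and two methyl groups from potassium methyltrifluoroborate, by a twofold carbonyl-directed vinylic C–H methylation.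
- Precursor: sodium methacrylate allylated by tert-butyl 2-(bromomethyl)acrylate, then cleavage of the tert-butyl ester.
- Rings: none is formed in the route; the only ring of the target, the 3,4-dimethoxyphenyl ring, is bought with the cinnamyl alcohol.

Key step: step 3

Remark on the chemistry: all four starting materials are assumed to be catalogue compounds, and each carboxylic acid is written as the free acid obtained after acidic work-up, although its silver salt is the species in the flask in step 3.

**Step 1**
Reactants: 1 sodium methacrylate; 2 tert-butyl 2-(bromomethyl)acrylate
Product: 3 tert-butyl 2-(methacryloyloxymethyl)acrylate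
Conditions: 1 (1.5 equiv), Bu4NI (cat.), BHT (cat.), DMF, 0 °C to rt
Reagents that add atoms: none
Why: O-alkylation of a carboxylate by a doubly activated allylic bromide (SN2 substitution; the SN2′ mode gives the same constitution because the two CH2 termini of the 2-substituted allyl unit are equivalent), with no stereo element created.

**Step 2**
Reactants: 3 tert-butyl 2-(methacryloyloxymethyl)acrylate
Product: 4 2-(methacryloyloxymethyl)acrylic acid
Conditions: CF3CO2H/CH2Cl2 (1:3), BHT (cat.), 0 °C to rt; toluene co-evaporation
Reagents that add atoms: none
Why: acidolysis of a tert-butyl ester by alkyl–oxygen cleavage (loss of the tert-butyl cation as 2-methylpropene) is selective because the primary allylic methacrylate ester and the two electron-poor alkenes are inert to anhydrous CF3CO2H.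

**Step 3**
Reactants: 4 2-(methacryloyloxymethyl)acrylic acid; 5 potassium methyltrifluoroborate (two methyl groups transferred)
Product: 7 (Z)-2-{[(Z)-2-methylbut-2-enoyl]oxymethyl}but-2-enoic acid, via (Z)-2-(methacryloyloxymethyl)but-2-enoic acid 6 (not isolated)
Conditions: [Cp*RhCl2]2 (5 mol %), AgSbF6 (20 mol %), Ag2CO3 (4 equiv), 5 (6 equiv), slow addition of 4, (CF3)2CHOH, 60 °C, argon; then aq. HCl work-up
Reagents that add atoms: potassium methyltrifluoroborate (compound 5), C[B-](F)(F)F.[K+]
Why: Proposed new method: after chloride abstraction by AgSbF6 the cationic Cp*Rh complex of trivalent rhodium binds the carboxylate of 4 and cleaves the vinylic C3–H bond cis to C1 by concerted metalation–deprotonation, giving a transient five-membered rhodacycle (Rh, O, C1, C2, C3); methyl transfer from boron and C–C reductive elimination then place CH3 on C3 with retention, and Ag2CO3 returns monovalent rhodium to the trivalent state. The same cycle, now steered by the weaker ester carbonyl oxygen of the methacrylate in the unisolated mono-methyl acid 6, should install the second methyl and turn the methacrylate into the angelate. The closest known reaction types are the carboxylate- and ester-directed Z-selective vinylic C–H olefination and annulation of acrylic acids and acrylates under Cp*Rh catalysis with trivalent rhodium, and the chelation-assisted C–H methylation of arenes with potassium methyltrifluoroborate and a silver oxidant; a twofold vinylic methylation has not been shown. No ring is closed (the rhodacycles are transient) and no stereocentre is formed; both new double bonds are Z because the methyl can only enter the site the chelated metal occupied, so the geometry is set kinetically and does not depend on the lower stability of the Z isomers. The step needs site selectivity for the hydrogen cis to each carbonyl and a stop at one methyl per alkene: the chelate geometry secures the first, and the second follows because the remaining C3–H is trans to the carbonyl and cannot be reached. Insertion of the rhodium–vinyl bond into a second acrylate, the main side path, is disfavoured by the 1,1-disubstitution of both alkenes and is held back further by adding 4 slowly to an excess of the methyl donor, and the electron-rich styrene is introduced only afterwards.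

**Step 4**
Reactants: 7 (Z)-2-{[(Z)-2-methylbut-2-enoyl]oxymethyl}but-2-enoic acid; 8 (E)-3-(3,4-dimethoxyphenyl)prop-2-en-1-ol
Product: 9 Morinin L, (E)-3-(3,4-dimethoxyphenyl)allyl (Z)-2-{[(Z)-2-methylbut-2-enoyl]oxymethyl}but-2-enoate
Conditions: PPh3, DIAD, THF, 0 °C (betaine preformed); then 8, then 7, 0 °C to rt
Reagents that add atoms: none
Why: Mitsunobu esterification: the hydroxyl of 8 becomes an alkoxyphosphonium leaving group and is displaced at the primary allylic carbon by the carboxylate of 7, so the acyl carbon of 7 is never activated, the two Z alkenes and the E styrene are retained, and no stereocentre is formed.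

**Compound list**

1 | sodium methacrylate | C=C(C)C(=O)[O-].[Na+] | starting material
2 | tert-butyl 2-(bromomethyl)acrylate | C=C(CBr)C(=O)OC(C)(C)C | starting material
3 | tert-butyl 2-(methacryloyloxymethyl)acrylate | C=C(C)C(=O)OCC(=C)C(=O)OC(C)(C)C | intermediate
4 | 2-(methacryloyloxymethyl)acrylic acid | C=C(C)C(=O)OCC(=C)C(=O)O | intermediate
5 | potassium methyltrifluoroborate | C[B-](F)(F)F.[K+] | starting material
6 | (Z)-2-(methacryloyloxymethyl)but-2-enoic acid | C=C(C)C(=O)OC/C(=C/C)C(=O)O | intermediate
7 | (Z)-2-{[(Z)-2-methylbut-2-enoyl]oxymethyl}but-2-enoic acid | C/C=C(/C)C(=O)OC/C(=C/C)C(=O)O | intermediate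
8 | (E)-3-(3,4-dimethoxyphenyl)prop-2-en-1-ol | OC/C=C/c1ccc(OC)c(OC)c1 | starting material
9 | Morinin L | C/C=C(/C)C(=O)OC/C(=C/C)C(=O)OC/C=C/c1ccc(OC)c(OC)c1 | target

**Total step count:** 4
**Longest linear sequence:** 4 steps (1 and 2 to 9)

**Steps most likely to fail**

1. Step 3 (Proposed new method). Three processes may defeat it:
   - The reaction may stall after the carboxylate-directed methylation, because the ester carbonyl binds rhodium too weakly for the second C–H cleavage.
   - The vinyl–rhodium bond may insert into the 2-(acyloxymethyl)acrylate of another molecule and then undergo β-oxygen elimination, which expels methacrylate and oligomerises the substrate.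
   - The methyl donor may be consumed by protodeboronation or homocoupling before transmetalation.

   Fallback, known chemistry: it replaces steps 1 to 3, so it sets out from none of the numbered compounds but from commercial (E)-but-2-enal, and it comes back to the route at compound 7. α-Iodination (I2, K2CO3, DMAP cat., THF/H2O) should give (Z)-2-iodobut-2-enal F1, in which iodine is cis to the methyl group. Luche reduction (NaBH4, CeCl3, MeOH, 0 °C) gives (Z)-2-iodobut-2-en-1-ol F2. Alkoxycarbonylation of the vinyl iodide with retention (PdCl2(PPh3)2 cat., CO, K2CO3, 2-(trimethylsilyl)ethanol, DMF, 60 °C) gives 2-(trimethylsilyl)ethyl (Z)-2-(hydroxymethyl)but-2-enoate F3, whose methyl is now cis to the new carbonyl. Mitsunobu esterification with commercial angelic acid (PPh3, DIAD, THF) gives 2-(trimethylsilyl)ethyl (Z)-2-{[(Z)-2-methylbut-2-enoyl]oxymethyl}but-2-enoate F4. Bu4NF in THF at 0 °C removes the silylethyl group and gives 7, which goes on into step 4.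

2. Step 4. Triphenylphosphine that has not been bound as betaine may add in conjugate fashion to the 2-(acyloxymethyl)enoate of 7 and displace the angelate. The electron-rich cinnamyl oxyphosphonium ion may also ionise, leading to allylic transposition to the branched 1-arylallyl ester.

   Fallback: it sets out from 8 and comes back at 9. Alcohol 8 is converted with MsCl, Et3N and LiCl in THF at 0 °C into (E)-4-(3-chloroprop-1-en-1-yl)-1,2-dimethoxybenzene F5. The caesium carboxylate of 7 (Cs2CO3, DMF, rt) is then alkylated with F5 to give 9. No phosphine is present, and the acyl carbon of 7 still is never activated.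

3. Step 2. Material may be lost by polymerisation of the bis-acrylate while the acid is concentrated, and the tert-butyl cation may be trapped by the methacrylate alkene.

   Fallback: it sets out from 1 and comes back at 4, without a protecting group. Commercial 2-(bromomethyl)acrylic acid is stirred with a fivefold excess of 1 in DMF/water at rt, so that methacrylate outcompetes the substrate's own carboxylate for the allylic bromide. Acidification and removal of methacrylic acid under vacuum should leave 4 directly.

**Further compounds**

F1 | step 3 | (Z)-2-iodobut-2-enal | C/C=C(\I)C=O
F2 | step 3 | (Z)-2-iodobut-2-en-1-ol | C/C=C(\I)CO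
F3 | step 3 | 2-(trimethylsilyl)ethyl (Z)-2-(hydroxymethyl)but-2-enoate | C/C=C(/CO)C(=O)OCC[Si](C)(C)C
F4 | step 3 | 2-(trimethylsilyl)ethyl (Z)-2-{[(Z)-2-methylbut-2-enoyl]oxymethyl}but-2-enoate | C/C=C(/C)C(=O)OC/C(=C/C)C(=O)OCC[Si](C)(C)C
F5 | step 4 | (E)-4-(3-chloroprop-1-en-1-yl)-1,2-dimethoxybenzene | ClC/C=C/c1ccc(OC)c(OC)c1
F0 | step 2 | none | none
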